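**Retrosynthetic overview**
- Target 15 ⇐ axial methyl addition to α-silyloxy ketone 13 ⇐ Rubottom oxidation of silyl enol ether 11 ⇐ methylenation of linker ketone 10.
- 10 ⇐ Mukaiyama–Michael union of enone 4 (ring A) with silyl enol ether 9 (ring B); this forms the ring A–CH2 bond trans to the isopropenyl group.
- 4 ⇐ prenal 1 + methyl vinyl ketone 2: organocatalytic dienamine α-Michael addition sets the isopropenyl-bearing centre, then aldol condensation closes ring A.
- 9 ⇐ methyl ketone 8 ⇐ organocatalytic α-bromination of the achiral Weinreb keto-amide 5, MeMgBr addition anti to Br, equilibration of the acetyl-bearing centre.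
- Ring order: ring B is present in 5; ring A is formed in step 1; the rings are joined in step 5.

Assumption: 5 is bought (otherwise one amidation of 4-oxocyclohexanecarboxylic acid), and the catalyst antipode in step 1 follows the usual steric-shielding models; if that sense proves opposite, the mirror-image catalyst is used.

**Step 1**
Reactants: 1 3-methylbut-2-enal (prenal); 2 but-3-en-2-one (methyl vinyl ketone)
Product: 4 (4S)-4-(prop-1-en-2-yl)cyclohex-2-en-1-one, via keto-aldehyde 3 (not isolated)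
Conditions: (R)-2-[methoxy(diphenyl)methyl]pyrrolidine (10 mol %), ethyl 3,4-dihydroxybenzoate (20 mol %), neat, 4 °C; then toluene, TsOH·H2O (10 mol %), 4 Å MS, 40 °C
Reagents that add atoms: none
Why: Proposed new method: the (E)-s-trans dienamine from 1 and the (R)-prolinol ether carries its largest HOMO coefficient at the α-carbon, which adds to catechol-activated 2 on the face away from the CPh2OMe group to set C-2 of 3 as R (the α-branched product no longer condenses with the catalyst), and acid-catalysed intramolecular aldol condensation then closes ring A without touching that centre; the closest known reactions are the diarylprolinol-ether enamine Michael addition of saturated aldehydes to enones and α-selective dienamine alkylations.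

**Step 2**
Reactants: 5 N-methoxy-N-methyl-4-oxocyclohexane-1-carboxamide
Product: 6 (1S,3R)-3-bromo-N-methoxy-N-methyl-4-oxocyclohexane-1-carboxamide
Conditions: trans-4,5-diphenylimidazolidine (20 mol %, the one antipode that gives the 3R bromide), PhCO2H (20 mol %), 4,4-dibromo-2,6-di-tert-butylcyclohexa-2,5-dien-1-one (1.0 equiv), CH2Cl2/pentane, −30 °C; cold silica plug, used at once
Reagents that add atoms: 4,4-dibromo-2,6-di-tert-butylcyclohexa-2,5-dien-1-one, CC(C)(C)C1=CC(Br)(Br)C=C(C(C)(C)C)C1=O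
Why: Enamine-catalysed asymmetric α-bromination in which the C2-symmetric catalyst fixes the C–Br centre as 3R; axial attack gives mainly the 1,3-trans isomer shown (some 1R epimer), which does not matter because C-1 is equilibrated in step 3.

**Step 3**
Reactants: 6 (1S,3R)-3-bromo-N-methoxy-N-methyl-4-oxocyclohexane-1-carboxamide
Product: 8 1-[(1R,3R,4S)-3-bromo-4-hydroxy-4-methylcyclohexyl]ethan-1-one, via C-1 epimer 7 (not isolated)
Conditions: MeMgBr (3.3 equiv), THF, −78 → 0 °C, aq. NH4Cl; then K2CO3, MeOH, 23 °C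
Reagents that add atoms: methylmagnesium bromide, C[Mg]Br
Why: Grignard addition to the α-bromo ketone occurs anti to the C–Br bond (Cornforth/polar Felkin–Anh), giving the cis bromohydrin (4S), and the Weinreb amide gives the methyl ketone; base-mediated enolisation then equilibrates C-1 to the isomer with acetyl, Br and Me all equatorial (estimated 5–8:1, minor 7 separated and recycled).

**Step 4**
Reactants: 8 1-[(1R,3R,4S)-3-bromo-4-hydroxy-4-methylcyclohexyl]ethan-1-one
Product: 9 trimethyl({1-[(1R,3R,4S)-3-bromo-4-methyl-4-[(trimethylsilyl)oxy]cyclohexyl]ethenyl}oxy)silane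
Conditions: LiN(iPr)2 (2.3 equiv), Me3SiCl (4 equiv), THF, −78 °C (in situ quench); Et3N, → 0 °C
Reagents that add atoms: chlorotrimethylsilane, C[Si](C)(C)Cl
Why: Kinetic enolisation at the methyl group with in situ silylation gives the terminal silyl enol ether and silylates the tertiary alkoxide, and no stereocentre is touched because the ring methine is not deprotonated at −78 °C.

**Step 5**
Reactants: 4 (4S)-4-(prop-1-en-2-yl)cyclohex-2-en-1-one; 9 trimethyl({1-[(1R,3R,4S)-3-bromo-4-methyl-4-[(trimethylsilyl)oxy]cyclohexyl]ethenyl}oxy)silane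
Product: 10 1-[(1R,3R,4S)-3-bromo-4-methyl-4-[(trimethylsilyl)oxy]cyclohexyl]-2-[(1R,6S)-6-(prop-1-en-2-yl)-3-[(trimethylsilyl)oxy]cyclohex-2-en-1-yl]ethan-1-one
Conditions: [Ph3C][SbCl6] (5 mol %), CH2Cl2, −78 °C; pyridine quench
Reagents that add atoms: none
Why: Trityl-cation-catalysed Mukaiyama–Michael addition with silyl transfer, in which the enol ether adds to C-3 of 4 anti to the C-4 isopropenyl group (new centre R, trans) and the ring A ketone is delivered as a regiodefined silyl enol ether.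

**Step 6**
Reactants: 10 (Mukaiyama–Michael adduct)
Product: 11 trimethyl{[(1S,2R,4R)-2-bromo-1-methyl-4-(3-{(1R,6S)-6-(prop-1-en-2-yl)-3-[(trimethylsilyl)oxy]cyclohex-2-en-1-yl}prop-1-en-2-yl)cyclohexyl]oxy}silane
Conditions: Cp2Ti(μ-CH2)(μ-Cl)AlMe2 (1.3 equiv), pyridine (cat.), THF/toluene, −40 → 0 °C; aq. NaOH, basic Al2O3 filtration
Reagents that add atoms: Tebbe reagent Cp2Ti(μ-CH2)(μ-Cl)AlMe2, C[Al-]1(C)C[Ti](C2C=CC=C2)(C2C=CC=C2)[Cl+]1
Why: Tebbe methylenation converts the only free ketone into the 1,1-disubstituted alkene under non-basic conditions, so the adjacent ring B methine is not epimerised and the silyl enol ether is untouched.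

**Step 7**
Reactants: 11 (bis-silyl triene)
Product: 13 (2S,3R,4S)-3-{2-[(1R,3R,4S)-3-bromo-4-methyl-4-[(trimethylsilyl)oxy]cyclohexyl]prop-2-en-1-yl}-4-(prop-1-en-2-yl)-2-[(trimethylsilyl)oxy]cyclohexan-1-one, via silyloxy epoxide 12 (not isolated)
Conditions: dimethyldioxirane (1.05 equiv), acetone/CH2Cl2, −78 °C; → 23 °C
Reagents that add atoms: dimethyldioxirane, CC1(C)OO1
Why: Rubottom oxidation, in which the electron-rich enol ether is epoxidised far faster than the two 1,1-disubstituted alkenes and anti to the adjacent side chain, and 1,4-silyl shift gives the all-equatorial (also thermodynamic) 2S silyloxy ketone.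

**Step 8**
Reactants: 13 (α-silyloxy ketone)
Product: 15 (1S,2S,3R,4S)-3-{2-[(1R,3R,4S)-3-bromo-4-hydroxy-4-methylcyclohexyl]prop-2-en-1-yl}-1-methyl-4-(prop-1-en-2-yl)cyclohexane-1,2-diol, via bis-silyl ether 14 (not isolated)
Conditions: MeAl(OAr)2 (Ar = 2,6-tBu2-4-MeC6H2, 3 equiv), toluene, −78 °C, then MeLi (3 equiv); 1 M HCl, THF, 0 → 23 °C
Reagents that add atoms: methyllithium, [Li]C
Why: The bulky aluminium aryloxide complexes the carbonyl from the equatorial side so that MeLi attacks axially (amphiphilic carbonyl alkylation), giving the equatorial tertiary alcohol with axial methyl (1S, trans-diol), and the acidic work-up cleaves both trimethylsilyl ethers.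

**Compound list**
1 | 3-methylbut-2-enal | CC(C)=CC=O | starting material
2 | but-3-en-2-one | CC(=O)C=C | starting material
3 | (2R)-5-oxo-2-(prop-1-en-2-yl)hexanal | O=C[C@@H](C(C)=C)CCC(C)=O | intermediate (not isolated)
4 | (4S)-4-(prop-1-en-2-yl)cyclohex-2-en-1-one | O=C1C=C[C@@H](C(C)=C)CC1 | intermediate
5 | N-methoxy-N-methyl-4-oxocyclohexane-1-carboxamide | CON(C)C(=O)C1CCC(=O)CC1 | starting material
6 | (1S,3R)-3-bromo-N-methoxy-N-methyl-4-oxocyclohexane-1-carboxamide (major epimer) | CON(C)C(=O)[C@H]1CCC(=O)[C@H](Br)C1 | intermediate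
7 | 1-[(1S,3R,4S)-3-bromo-4-hydroxy-4-methylcyclohexyl]ethan-1-one | CC(=O)[C@H]1CC[C@](C)(O)[C@H](Br)C1 | intermediate (not isolated)
8 | 1-[(1R,3R,4S)-3-bromo-4-hydroxy-4-methylcyclohexyl]ethan-1-one | CC(=O)[C@@H]1CC[C@](C)(O)[C@H](Br)C1 | intermediate
9 | trimethyl({1-[(1R,3R,4S)-3-bromo-4-methyl-4-[(trimethylsilyl)oxy]cyclohexyl]ethenyl}oxy)silane | C=C(O[Si](C)(C)C)[C@@H]1CC[C@](C)(O[Si](C)(C)C)[C@H](Br)C1 | intermediate
10 | 1-[(1R,3R,4S)-3-bromo-4-methyl-4-[(trimethylsilyl)oxy]cyclohexyl]-2-[(1R,6S)-6-(prop-1-en-2-yl)-3-[(trimethylsilyl)oxy]cyclohex-2-en-1-yl]ethan-1-one | O=C(C[C@@H]1[C@@H](C(=C)C)CCC(O[Si](C)(C)C)=C1)[C@@H]1CC[C@](C)(O[Si](C)(C)C)[C@H](Br)C1 | intermediate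
11 | trimethyl{[(1S,2R,4R)-2-bromo-1-methyl-4-(3-{(1R,6S)-6-(prop-1-en-2-yl)-3-[(trimethylsilyl)oxy]cyclohex-2-en-1-yl}prop-1-en-2-yl)cyclohexyl]oxy}silane | C=C(C[C@@H]1[C@@H](C(=C)C)CCC(O[Si](C)(C)C)=C1)[C@@H]1CC[C@](C)(O[Si](C)(C)C)[C@H](Br)C1 | intermediate
12 | 2-silyloxy oxirane of 11 (oxygen added to the ring A enol ether on the face anti to the adjacent side chain) | C=C(C[C@@H]1[C@@H](C(=C)C)CC[C@@]2(O[Si](C)(C)C)O[C@@H]12)[C@@H]1CC[C@](C)(O[Si](C)(C)C)[C@H](Br)C1 | intermediate (not isolated)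
13 | (2S,3R,4S)-3-{2-[(1R,3R,4S)-3-bromo-4-methyl-4-[(trimethylsilyl)oxy]cyclohexyl]prop-2-en-1-yl}-4-(prop-1-en-2-yl)-2-[(trimethylsilyl)oxy]cyclohexan-1-one | C=C(C[C@@H]1[C@@H](C(=C)C)CCC(=O)[C@H]1O[Si](C)(C)C)[C@@H]1CC[C@](C)(O[Si](C)(C)C)[C@H](Br)C1 | intermediate
14 | (1S,2S,3R,4S)-3-{2-[(1R,3R,4S)-3-bromo-4-methyl-4-[(trimethylsilyl)oxy]cyclohexyl]prop-2-en-1-yl}-1-methyl-4-(prop-1-en-2-yl)-2-[(trimethylsilyl)oxy]cyclohexan-1-ol | C=C(C[C@@H]1[C@@H](C(=C)C)CC[C@](C)(O)[C@H]1O[Si](C)(C)C)[C@@H]1CC[C@](C)(O[Si](C)(C)C)[C@H](Br)C1 | intermediate (not isolated)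
15 | (1S,2S,3R,4S)-3-{2-[(1R,3R,4S)-3-bromo-4-hydroxy-4-methylcyclohexyl]prop-2-en-1-yl}-1-methyl-4-(prop-1-en-2-yl)cyclohexane-1,2-diol | C=C(C[C@@H]1[C@@H](C(=C)C)CC[C@](C)(O)[C@H]1O)[C@@H]1CC[C@](C)(O)[C@H](Br)C1 | target

**Step count and risks**
Total steps: 8. Longest linear sequence: 7 (steps 2–8, from 5).

The three steps most likely to fail are steps 1, 5 and 8.

For step 1 (the proposed new reaction) the risks are γ-attack or a [4+2] pathway of the dienamine, and loss of ee in 3 by enolisation toward the isopropenyl group during cyclisation. The fallback uses known chemistry and sets out not from 1 and 2 but from achiral 4-(prop-1-en-2-yl)cyclohexan-1-one F1. Enantiotopic deprotonation with lithium (R,R)-bis(1-phenylethyl)amide and LiCl in THF at −100 °C with Me3SiCl in situ gives trimethyl{[(4S)-4-(prop-1-en-2-yl)cyclohex-1-en-1-yl]oxy}silane F2. Saegusa–Ito oxidation of F2 with Pd(OAc)2 in MeCN gives the enone, and the fallback comes back to the route at 4.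

For step 5 the risks are low reactivity of the hindered enol ether toward the γ-substituted enone and hydrolysis of the product enol ether. The fallback sets out from 9. MeLi in THF at 0 °C releases the lithium enolate, and PhNTf2 traps it as 1-[(1R,3R,4S)-3-bromo-4-methyl-4-[(trimethylsilyl)oxy]cyclohexyl]ethenyl trifluoromethanesulfonate F3. Kumada coupling of F3 with Me3SiCH2MgCl and Pd(PPh3)4 (5 mol %) in THF gives trimethyl{[(1S,2R,4R)-2-bromo-1-methyl-4-[3-(trimethylsilyl)prop-1-en-2-yl]cyclohexyl]oxy}silane F4. Catalytic Hosomi–Sakurai conjugate allylation of 4 with F4 (InCl3 10 mol %, Me3SiCl, CH2Cl2, −30 °C, non-aqueous work-up) gives the silyl enol ether directly, so the fallback comes back at 11 and step 6 is not needed.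

For step 8 the risk is that the α-silyloxy group disturbs the aluminium complexation and equatorial attack gives the cis-diol. The fallback sets out from 13. Dimethylsulfonium methylide (Me3S+ I−, KN(SiMe3)2, THF, −10 °C) attacks axially and gives the 1-oxaspiro[2.5]octane spiro-epoxide F5, with CH2 axial and oxygen equatorial. LiAlH4 in Et2O at −20 → 0 °C opens F5 at the CH2 carbon; the hindered secondary bromide is expected to react more slowly. This gives the axial-methyl tertiary alcohol, so the fallback comes back at 14, which the acidic work-up of step 8 converts into 15.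

**Further compounds**
F1 | step 1 | 4-(prop-1-en-2-yl)cyclohexan-1-one | CC(=C)C1CCC(=O)CC1
F2 | step 1 | trimethyl{[(4S)-4-(prop-1-en-2-yl)cyclohex-1-en-1-yl]oxy}silane | C[Si](C)(C)OC1=CC[C@@H](C(C)=C)CC1
F3 | step 5 | 1-[(1R,3R,4S)-3-bromo-4-methyl-4-[(trimethylsilyl)oxy]cyclohexyl]ethenyl trifluoromethanesulfonate | C=C(OS(=O)(=O)C(F)(F)F)[C@@H]1CC[C@](C)(O[Si](C)(C)C)[C@H](Br)C1
F4 | step 5 | trimethyl{[(1S,2R,4R)-2-bromo-1-methyl-4-[3-(trimethylsilyl)prop-1-en-2-yl]cyclohexyl]oxy}silane | C=C(C[Si](C)(C)C)[C@@H]1CC[C@](C)(O[Si](C)(C)C)[C@H](Br)C1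
F5 | step 8 | spiro-epoxide of 13 (1-oxaspiro[2.5]octane at the former ketone carbon, CH2 axial and cis to the adjacent OSiMe3) | C=C(C[C@@H]1[C@@H](C(=C)C)CC[C@]3(OC3)[C@H]1O[Si](C)(C)C)[C@@H]1CC[C@](C)(O[Si](C)(C)C)[C@H](Br)C1
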